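The earlier runs and the new flask come from a simulation with constants of no real substance, noise included.

Two numbers and one choice are asked of these flasks, and I try one integrated rate on them.

| flask | substrate | partner | temperature | remark | time |
|---|---|---|---|---|---|
| alpha | 1 M | 1.7 equiv | 95 °C | run made earlier |  |
| epsilon | 1 M | 1.7 equiv | 106 °C | run made earlier |  |
| south | 1.0 M | 2.50 equiv | 90 °C |  | 6.0 d |
| north-west | 1.0 M | 2.50 equiv | 110 °C |  | 6.0 d |

- alpha (time / d: target / %): 0.250: 1.9; 0.417: 3.0; 0.625: 4.7; 1.04: 11.0; 1.67: 20.3; 2.50: 26.6; 4.00: 40.3
- epsilon (time / h: target / %): 2.50: 0.6; 5.00: 3.4; 6.00: 5.8; 12.0: 16.6; 20.0: 27.1; 25.0: 31.2; 40.0: 42.5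

(readings scatter by 1 percentage point)

- the flask that comes out highest in amount of target, in percent of the substrate charged, or "all alike" when all lie within 1.5 percentage points (south / north-west / all alike)
- target at the end, in percent of the substrate charged, south
- target at the end, in percent of the substrate charged, north-west

At the board, the first chemist lets the unreacted fraction of the charged substrate fall in proportion to itself, so that it goes as exp(−kt) and target is the rest. A single reading then gives k, and he takes the last of each run, well past the slow start. The alpha run gives 0.129 d⁻¹ and the epsilon run 0.332 d⁻¹. Spreading ln k evenly over temperature, he gets for south the clock constant, a pseudo-first-order constant, of 0.0839 d⁻¹, and for north-west 0.468 d⁻¹. Over 6.0 d these give 39.6% for south and 94.0% for north-west.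

The second chemist replies that the rate must go with partner too. These flasks carry 2.50 equiv against 1.7 equiv in the runs, so the clock should run 1.47 times faster. That gives 52.3% for south and 98.4% for north-west.

Both runs hold partner at the same charge, so the readings cannot judge between them. I commit to the first reckoning, the one that uses what was read, and both put north-west highest.

The forecast, 51% for south, 90% for north-west and north-west highest, stood with the second chemist, somewhat lower than his figures, on the words “both runs fit roughly first order in each reactant”.

South gives 35.5% and north-west 70.2%, so north-west is highest. With partner alone raised from the alpha run's charge to south's, the alpha run at the time of its last reading, without the scatter, holds 38.0% against 37.7%; the second chemist's view gets its region in north-west at low charge, where the answer has moved 5 points by 0.961 equiv. The clock gave 39.6% for south against 35.5%. For north-west its 94.0% stands above 70.2% and above the 73.1% that flask holds after 60.0 d, so north-west's clock is read up to that level.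

    substrate ⇌ open intermediate (K = 1.00, k = 0.0320 h⁻¹, Ea = 120 kJ mol⁻¹, ΔH = −38.0 kJ mol⁻¹)
    partner → second intermediate (k = 0.0820 h⁻¹, Ea = 129 kJ mol⁻¹)
    open intermediate + second intermediate → target (k = 1.60 M⁻¹ h⁻¹, Ea = 74.0 kJ mol⁻¹)
    2 second intermediate → homo product (k = 0.0410 M⁻¹ h⁻¹, Ea = 115 kJ mol⁻¹)
    substrate ⇌ dormant form (K = 2.50, k = 0.0290 h⁻¹, Ea = 126 kJ mol⁻¹, ΔH = −16.0 kJ mol⁻¹)
    (constants at 110 °C)

For south read at 40 h, the clock gives 13.0%, below that level, and the computed flask holds 12.4%.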